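Set the loss of X beside the loss of Q. Once Z is gone, the step X + Q → G is the one candidate step that touches either of them, so the two rates are equal, and their ratio is one at every moment, whatever the clock says. Time drops out, and the difference D = cX − cQ stands still. Call D the excess. Its value follows from counting: each Z turned takes one X and gives one Q, and each G takes one further X and one Q. Hence, with Z gone, D is the X charged less two charges of Z.

| setting | green | teal | blue | elm | larch | ash | maple | oak |
|---|---|---|---|---|---|---|---|---|
| Z | 10 mM | 10 mM | 10 mM | 10 mM | 10 mM | 10 mM | 10 mM | 10 mM |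
| X | 0.10 equiv | 1.1 equiv | 11 equiv | 0.120 equiv | 0.300 equiv | 1.00 equiv | 3.00 equiv | 10.0 equiv |
| remark | run made earlier | run made earlier | run made earlier |  |  |  |  |  |
| time |  |  |  | 2.0 d | 2.0 d | 2.0 d | 2.0 d | 2.0 d |

- green (time / h: Q / %, Z / %): 4.00: 0, 99.6; 12.0: 1.2, 97.8; 20.0: 2.6, 97.4; 30.0: 4.3, 95.3
- teal (time / h: Q / %, Z / %): 2.50: 5.1, 94.2; 6.00: 21.3, 77.0; 15.0: 62.5, 29.6; 30.0: 75.5, 12.3
- blue (time / h: Q / %, Z / %): 8.00: 16.1, 0; 15.0: 3.3, 0; 25.0: 0.2, 1.0; 30.0: 0, 0

(readings scatter by 0.5 percentage points)

- what was read earlier has a scatter of 0.5 percentage points, one standard deviation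
- candidate steps: Z + X + J -> Q + 2 J; Z + X -> Q + J; X + Q -> G
- "hardly changes" means that all values lie within two and a half points (for a concentration: within two and a half percent of the largest)

1. amount of Q at the end, in percent of the Z charged for elm, larch, ash, maple, oak, in this order
2. how the row runs (falls all the way / hardly changes / rises all the way / rises, then falls / falls, then rises)

Read the blue table row by row. Z, the limiting reagent there, already stands at 0% in the first row, so the rule applies from 8.00 h on, with D = 90.0 mM. The first row gives cQ = 1.61 mM. The second, at 15.0 h, gives 0.330 mM. The third reads 0.2%, inside the scatter of 0.5 percentage points, so leave it and the last row out.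

Now use D. Write the loss of Q as k·cX·cQ, with k the rate constant of X + Q → G, and put cX = D + cQ into it; then cQ/(D + cQ) decays exponentially with rate constant k·D. The first two rows then give k = 0.00249 /mM/h, as a reading.

For maple, the excess D, the X charged less two charges of Z, is 10.0 mM. Start the clock crudely at the charge, with Z in maple counted as Q already. Reckoned so, the ratio cQ/(D + cQ) after 2.0 d comes to 0.151, so my figure for Q in maple is 17.8%.

For oak, D is 80.0 mM, so the reckoned decay time of that ratio is 5.02 h, shorter than the 2.0 d allowed, and I expect Q near zero there. Each Q made takes one X, so Q in elm and larch stays under the X charged, 0.120 equiv and 0.300 equiv. Teal, close to ash in its charge of X, reads 75.5% at 30.0 h. So I expect the row to rise, then fall.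

The forecast gives 7.7%, 24%, 71%, 20% and 0%, rises, then falls, with maple higher than my figure, and says “Oak destroys Q completely”.

    Z + X + J → Q + 2 J (k = 3800 /M²/h)
    Z + X → Q + J (k = 1.20 /M/h)
    X + Q → G (k = 2.70 /M/h)

The flasks give 8.27%, 25.2%, 74.4%, 17.4% and 0%, so the row rises, then falls. Maple ends with G at 82.6%. Add its excess 10.0 mM to its final cQ and you get 11.7 mM, which is 39.1% of the X charged, and X stands at 39.1% of its charge. In oak, the excess 80.0 mM is 80.0% of the X charged, and at 2.00 d X stands at 80.0% of its charge.

All runs were generated by integration for an exercise, noise included.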